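**Retrosynthetic overview**

1. Drimane numbering is used: C3 carries the ester, C4 the gem-dimethyl group, C5/C10 are the ring-fusion carbons, C8 carries the methylidene C12, C9 carries C11H2–O; the target is (3R,5S,9R,10R). Last operations: C11–O–aryl (Mitsunobu), C3 ester (acylation), C3–OH (reduction of a 3-ketone).
2. C5–H (trans to C10–CH3) and the second C4 methyl come from Li/NH3 reductive methylation of a Δ4-3-ketone; ring A (second carbocycle) comes from an aldol condensation C4=C5 between a 3-oxopentyl chain on C10 and a C5 ketone.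
3. Ring B (first carbocycle) is closed at C5–C6 by iodine–lithium exchange at C6 and attack on the carbonyl C5 of a γ-butyrolactone: two electrophilic carbons (C6–I and acyl C5) are joined by polarity reversal at C6.
4. Enabling feature: the five-membered lactone ring O–C11–C9–C10–C5(=O). Its acyl carbon C5 lies 1,3 to the C9 side chain C8(=C12)–C7–C6, C10 is quaternary (no α-hydrogen), and the ring oxygen is the later C11–O; ring opening gives the C5 ketone for ring A and the free C11–OH.
5. Lactone (temporary ring, made first): C9 by Rh/(S)-BINAP 1,4-addition of the C6–C7–C8(=C12) alkenylboronate to furan-2(5H)-one; C10 by two enolate alkylations (ketal-protected 3-oxopentyl iodide, then MeI) anti to the C9 substituent. Ring order: lactone, then ring B, then ring A.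

Key step: step 9

**Route**

Step 1
Reactants: 1 3-bromobut-3-en-1-ol
Product: 2 tert-butyl[(3-bromobut-3-en-1-yl)oxy]dimethylsilane
Conditions: TBSCl, imidazole, CH2Cl2, 0 °C to rt
Reagents that add atoms: tert-butyldimethylsilyl chloride, CC(C)(C)[Si](C)(C)Cl
Why: Imidazole-mediated silylation of an unhindered primary alcohol should proceed cleanly and creates no stereocentre.

Step 2
Reactants: 2 tert-butyl[(3-bromobut-3-en-1-yl)oxy]dimethylsilane
Product: 3 tert-butyldimethyl{[3-(4,4,5,5-tetramethyl-1,3,2-dioxaborolan-2-yl)but-3-en-1-yl]oxy}silane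
Conditions: B2pin2, PdCl2(PPh3)2 (3 mol %), PPh3, KOPh, toluene, 50 °C
Reagents that add atoms: bis(pinacolato)diboron, CC1(C)OB(OC1(C)C)B1OC(C)(C)C(C)(C)O1
Why: Miyaura borylation of a 1-alkenyl bromide (oxidative addition, phenoxide-assisted transmetalation, reductive elimination) should give the 1,1-disubstituted alkenylboronate without touching the silyl ether.

Step 3
Reactants: 3 alkenylboronate; 4 furan-2(5H)-one
Product: 5 (4S)-4-{4-[(tert-butyldimethylsilyl)oxy]but-1-en-2-yl}oxolan-2-one
Conditions: [Rh(OH)(cod)]2 (2.5 mol %), (S)-BINAP (5.5 mol %), KOH (10 mol %), 1,4-dioxane/H2O (10:1), 40 °C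
Reagents that add atoms: none
Why: Hayashi–Miyaura asymmetric 1,4-addition, in which the alkenylrhodium–(S)-BINAP species should add to the butenolide face that leads to the (4S)-lactone (the facial sense that gives (S)-3-substituted cyclohexanones), so that C9 and the absolute configuration of the whole route are set by the catalyst.

Step 4
Reactants: 6 pent-1-en-3-one
Product: 7 2-ethyl-2-(2-iodoethyl)-1,3-dioxolane
Conditions: Me3SiCl, NaI, MeCN, −20 to 0 °C; then ethane-1,2-diol, rt
Reagents that add atoms: sodium iodide, [Na+].[I-]; ethane-1,2-diol, OCCO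
Why: Conjugate addition of iodotrimethylsilane formed in the flask to the enone, followed by ketalisation of the β-iodo ketone in the same pot, is an established way to β-halo ketals and creates no stereocentre.

Step 5
Reactants: 5 (4S)-lactone; 7 2-ethyl-2-(2-iodoethyl)-1,3-dioxolane
Product: 9 (3R,4S)-4-{4-[(tert-butyldimethylsilyl)oxy]but-1-en-2-yl}-3-[2-(2-ethyl-1,3-dioxolan-2-yl)ethyl]oxolan-2-one (3,4-trans), via lithium enolate 8 (not isolated)
Conditions: LiN(i-Pr)2, THF, −78 °C; then 7, DMPU, −78 to −20 °C
Reagents that add atoms: none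
Why: SN2 alkylation of a lactone lithium enolate by a primary iodide should occur anti to the C9 substituent, and since the C10 configuration made here is erased in step 6 only the new C10–C1 bond matters.

Step 6
Reactants: 9 (3R,4S)-lactone
Product: 11 (3S,4R)-4-{4-[(tert-butyldimethylsilyl)oxy]but-1-en-2-yl}-3-[2-(2-ethyl-1,3-dioxolan-2-yl)ethyl]-3-methyloxolan-2-one (methyl trans to the alkenyl group), via lithium enolate 10 (not isolated)
Conditions: LiN(i-Pr)2, THF, −78 °C; then MeI, −78 to −40 °C
Reagents that add atoms: iodomethane, CI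
Why: Enolate alkylation under 1,2-induction, in which the planar enolate 10 should take up MeI on the face anti to the C9 alkenyl group as β-substituted γ-butyrolactone enolates generally do, placing the methyl trans and the ketal chain cis to the alkenyl group and so fixing the quaternary C10.

Step 7
Reactants: 11 (3S,4R)-lactone silyl ether
Product: 12 (3S,4R)-3-[2-(2-ethyl-1,3-dioxolan-2-yl)ethyl]-4-(4-hydroxybut-1-en-2-yl)-3-methyloxolan-2-one
Conditions: Bu4NF, THF, 0 °C to rt
Reagents that add atoms: none
Why: Fluoride-induced desilylation should free the primary alcohol while the lactone, the ketal and both stereocentres (neither is enolisable) stay untouched.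

Step 8
Reactants: 12 primary alcohol
Product: 13 (3S,4R)-3-[2-(2-ethyl-1,3-dioxolan-2-yl)ethyl]-4-(4-iodobut-1-en-2-yl)-3-methyloxolan-2-one
Conditions: I2, PPh3, imidazole, CH2Cl2, 0 °C
Reagents that add atoms: iodine, II
Why: Appel-type iodination of a primary alcohol through its alkoxyphosphonium salt should give the iodide, with imidazole keeping the medium non-acidic for the ketal.

Step 9
Reactants: 13 iodo lactone
Product: 16 (2S,3R)-2-[2-(2-ethyl-1,3-dioxolan-2-yl)ethyl]-3-(hydroxymethyl)-2-methyl-4-methylidenecyclohexan-1-one, via alkyllithium 14 (not isolated), via lithium lactolate 15 (not isolated)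
Conditions: t-BuLi (2.1 equiv), Et2O/pentane, −78 °C, then to −40 °C; then H2O
Reagents that add atoms: none
Why: Iodine–lithium exchange turns the electrophilic C6 of 13 into the primary alkyllithium 14 (polarity reversal), which should add to the lactone carbonyl C5 through a six-membered transition state to give the bridged lithium lactolate 15 (a 6-oxabicyclo[3.2.1]octane), and the aqueous quench collapses the hemiketal to the hydroxy ketone 16; the closest known reaction types are the exchange-initiated cycloacylation of ω-iodo esters (Parham-type anionic cyclisation) and the SmI2-promoted intramolecular nucleophilic acyl substitution of iodoalkyl lactones. Ring B is closed by a 6-exo-trig addition at the acyl carbon, with C6 reaching C5 from the lactone face that carries the C9 side chain, roughly perpendicular to the O–C5=O plane. No new stereocentre survives the step: C5 is stereogenic only in 15, where the bicycle fixes it, and returns to sp2 in 16, while C9 and C10 carry no hydrogen that could be removed and pass through unchanged. The step needs exchange to outrun direct addition of t-BuLi to the carbonyl and needs mono-addition: exchange at a primary iodide is much faster than carbonyl addition at −78 °C, the quaternary C10 shields C5 from intermolecular attack and leaves no enolisable α-hydrogen, the second equivalent of t-BuLi is consumed by the tert-butyl iodide formed, and the ketone stays masked as lactolate 15 until the quench. The dioxolane and the 1,1-disubstituted alkene are inert to the carbanion, so the lactone carbonyl is the only electrophile within reach.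

Step 10
Reactants: 16 hydroxy ketone
Product: 17 (2S,3R)-2-[2-(2-ethyl-1,3-dioxolan-2-yl)ethyl]-2-methyl-4-methylidene-3-{[(triisopropylsilyl)oxy]methyl}cyclohexan-1-one
Conditions: i-Pr3SiCl, imidazole, DMAP (cat.), DMF, rt
Reagents that add atoms: chlorotriisopropylsilane, CC(C)[Si](Cl)(C(C)C)C(C)C
Why: Silylation of the primary hydroxyl should hold C11–O as a triisopropylsilyl ether that survives the acid, base and dissolving-metal steps that follow and prevents the hydroxyl from adding to C5.

Step 11
Reactants: 17 keto ketal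
Product: 19 (4aS,5R)-1,4a-dimethyl-6-methylidene-5-{[(triisopropylsilyl)oxy]methyl}-4,4a,5,6,7,8-hexahydronaphthalen-2(3H)-one, via diketone 18 (not isolated)
Conditions: PPTS, acetone/H2O, 55 °C; then KOH, MeOH, 60 °C
Reagents that add atoms: water, O
Why: Mild acid hydrolysis of the dioxolane followed by a Robinson-type intramolecular aldol condensation (C4 enolate of the ethyl ketone onto the C5 ketone, then dehydration) should close ring A as the tetrasubstituted enone, the competing bridged aldols being reversible and C9 and C10 not being epimerisable.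

Step 12
Reactants: 19 bicyclic enone
Product: 21 (5S,9R,10R)-11-[(triisopropylsilyl)oxy]drim-8(12)-en-3-one, via lithium enolate 20 (not isolated)
Conditions: Li (2.2 equiv), NH3(l)/THF, t-BuOH (1.0 equiv), −78 °C; then MeI (excess), −78 to −33 °C
Reagents that add atoms: iodomethane, CI
Why: Birch-type reductive alkylation of an enone, in which two-electron reduction gives a C5 carbanion that is protonated axially and anti to the C10 methyl group (trans ring fusion, the usual outcome for 10-methyl-Δ4-3-octalones) and the regiodefined lithium enolate 20 is then C-methylated at C4, the isolated 1,1-disubstituted alkene and the silyl ether being inert to Li/NH3.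

Step 13
Reactants: 21 trans-fused 4,4-dimethyl-3-ketone
Product: 22 (3R,5S,9R,10R)-11-[(triisopropylsilyl)oxy]drim-8(12)-en-3-ol (equatorial hydroxyl)
Conditions: NaBH4, MeOH/THF, 0 °C to rt
Reagents that add atoms: none
Why: Hydride reduction of a 4,4-dimethyl-3-ketone, in which borohydride should attack along the axial trajectory on the face of H5 (flanked only by axial hydrogens at C1 and C5) and so give the equatorial (3R)-alcohol.

Step 14
Reactants: 22 secondary alcohol; 23 3-methylbutanoyl chloride
Product: 24 (3R,5S,9R,10R)-11-[(triisopropylsilyl)oxy]drim-8(12)-en-3-yl 3-methylbutanoate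
Conditions: pyridine, DMAP (cat.), CH2Cl2, 0 °C to rt
Reagents that add atoms: none
Why: DMAP-catalysed acylation of the equatorial secondary alcohol with an acid chloride should give the ester with retention at C3.

Step 15
Reactants: 24 silyl ether ester
Product: 25 (3R,5S,9R,10R)-11-hydroxydrim-8(12)-en-3-yl 3-methylbutanoate
Conditions: Bu4NF, AcOH (buffer), THF, rt
Reagents that add atoms: none
Why: Buffered fluoride desilylation should free the primary C11 hydroxyl without cleaving the hindered C3 ester.

Step 16
Reactants: 25 primary alcohol; 26 7-hydroxy-2H-chromen-2-one (umbelliferone)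
Product: 27 (3R,5S,9R,10R)-11-[(2-oxo-2H-chromen-7-yl)oxy]drim-8(12)-en-3-yl 3-methylbutanoate (target, CNP0295317.1)
Conditions: PPh3, DIAD, THF, 0 °C to rt
Reagents that add atoms: none
Why: Mitsunobu etherification of a primary alcohol with an acidic phenol should form the aryl ether at the non-stereogenic C11 without affecting the ester, the alkene or the four stereocentres.

**Compound list**

1 | 3-bromobut-3-en-1-ol | C=C(Br)CCO | starting material
2 | tert-butyl[(3-bromobut-3-en-1-yl)oxy]dimethylsilane | C=C(Br)CCO[Si](C)(C)C(C)(C)C | intermediate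
3 | tert-butyldimethyl{[3-(4,4,5,5-tetramethyl-1,3,2-dioxaborolan-2-yl)but-3-en-1-yl]oxy}silane | C=C(CCO[Si](C)(C)C(C)(C)C)B1OC(C)(C)C(C)(C)O1 | intermediate
4 | furan-2(5H)-one | O=C1C=CCO1 | starting material
5 | (4S)-4-{4-[(tert-butyldimethylsilyl)oxy]but-1-en-2-yl}oxolan-2-one | O=C1C[C@@H](C(=C)CCO[Si](C)(C)C(C)(C)C)CO1 | intermediate
6 | pent-1-en-3-one | C=CC(=O)CC | starting material
7 | 2-ethyl-2-(2-iodoethyl)-1,3-dioxolane | CCC1(CCI)OCCO1 | intermediate
8 | lithium enolate of 5 (not isolated) | [Li+].[O-]C1=C[C@@H](C(=C)CCO[Si](C)(C)C(C)(C)C)CO1 | intermediate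
9 | (3R,4S)-4-{4-[(tert-butyldimethylsilyl)oxy]but-1-en-2-yl}-3-[2-(2-ethyl-1,3-dioxolan-2-yl)ethyl]oxolan-2-one | CCC1(OCCO1)CC[C@@H]2[C@@H](C(=C)CCO[Si](C)(C)C(C)(C)C)COC2=O | intermediate
10 | lithium enolate of 9 (not isolated) | [Li+].[O-]C1=C(CCC2(CC)OCCO2)[C@@H](C(=C)CCO[Si](C)(C)C(C)(C)C)CO1 | intermediate
11 | (3S,4R)-4-{4-[(tert-butyldimethylsilyl)oxy]but-1-en-2-yl}-3-[2-(2-ethyl-1,3-dioxolan-2-yl)ethyl]-3-methyloxolan-2-one | CCC1(OCCO1)CC[C@@]2(C)[C@@H](C(=C)CCO[Si](C)(C)C(C)(C)C)COC2=O | intermediate
12 | (3S,4R)-3-[2-(2-ethyl-1,3-dioxolan-2-yl)ethyl]-4-(4-hydroxybut-1-en-2-yl)-3-methyloxolan-2-one | CCC1(OCCO1)CC[C@@]2(C)[C@@H](C(=C)CCO)COC2=O | intermediate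
13 | (3S,4R)-3-[2-(2-ethyl-1,3-dioxolan-2-yl)ethyl]-4-(4-iodobut-1-en-2-yl)-3-methyloxolan-2-one | CCC1(OCCO1)CC[C@@]2(C)[C@@H](C(=C)CCI)COC2=O | intermediate
14 | primary alkyllithium (13 with Li in place of I; not isolated) | CCC1(OCCO1)CC[C@@]2(C)[C@@H](C(=C)CC[Li])COC2=O | intermediate
15 | lithium 8-[2-(2-ethyl-1,3-dioxolan-2-yl)ethyl]-8-methyl-2-methylidene-6-oxabicyclo[3.2.1]octan-5-olate (bridged lactolate; not isolated) | CCC1(OCCO1)CC[C@@]2(C)[C@@H]3CO[C@@]2([O-])CCC3=C.[Li+] | intermediate
16 | (2S,3R)-2-[2-(2-ethyl-1,3-dioxolan-2-yl)ethyl]-3-(hydroxymethyl)-2-methyl-4-methylidenecyclohexan-1-one | CCC1(OCCO1)CC[C@@]2(C)[C@H](CO)C(=C)CCC2=O | intermediate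
17 | (2S,3R)-2-[2-(2-ethyl-1,3-dioxolan-2-yl)ethyl]-2-methyl-4-methylidene-3-{[(triisopropylsilyl)oxy]methyl}cyclohexan-1-one | CCC1(OCCO1)CC[C@@]2(C)[C@H](CO[Si](C(C)C)(C(C)C)C(C)C)C(=C)CCC2=O | intermediate
18 | (2S,3R)-2-methyl-4-methylidene-2-(3-oxopentyl)-3-{[(triisopropylsilyl)oxy]methyl}cyclohexan-1-one (not isolated) | CCC(=O)CC[C@@]1(C)[C@H](CO[Si](C(C)C)(C(C)C)C(C)C)C(=C)CCC1=O | intermediate
19 | (4aS,5R)-1,4a-dimethyl-6-methylidene-5-{[(triisopropylsilyl)oxy]methyl}-4,4a,5,6,7,8-hexahydronaphthalen-2(3H)-one | C=C1CCC2=C(C)C(=O)CC[C@@]2(C)[C@@H]1CO[Si](C(C)C)(C(C)C)C(C)C | intermediate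
20 | lithium C3–C4 enolate of the trans-fused 4-methyl-3-ketone (not isolated) | C=C1CC[C@@H]2C(C)=C([O-])CC[C@@]2(C)[C@@H]1CO[Si](C(C)C)(C(C)C)C(C)C.[Li+] | intermediate
21 | (5S,9R,10R)-11-[(triisopropylsilyl)oxy]drim-8(12)-en-3-one | C=C1CC[C@@H]2C(C)(C)C(=O)CC[C@@]2(C)[C@@H]1CO[Si](C(C)C)(C(C)C)C(C)C | intermediate
22 | (3R,5S,9R,10R)-11-[(triisopropylsilyl)oxy]drim-8(12)-en-3-ol | C=C1CC[C@@H]2C(C)(C)[C@H](O)CC[C@@]2(C)[C@@H]1CO[Si](C(C)C)(C(C)C)C(C)C | intermediate
23 | 3-methylbutanoyl chloride | CC(C)CC(=O)Cl | starting material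
24 | (3R,5S,9R,10R)-11-[(triisopropylsilyl)oxy]drim-8(12)-en-3-yl 3-methylbutanoate | C=C1CC[C@@H]2C(C)(C)[C@H](OC(=O)CC(C)C)CC[C@@]2(C)[C@@H]1CO[Si](C(C)C)(C(C)C)C(C)C | intermediate
25 | (3R,5S,9R,10R)-11-hydroxydrim-8(12)-en-3-yl 3-methylbutanoate | C=C1CC[C@@H]2C(C)(C)[C@H](OC(=O)CC(C)C)CC[C@@]2(C)[C@@H]1CO | intermediate
26 | 7-hydroxy-2H-chromen-2-one | Oc1ccc2ccc(=O)oc2c1 | starting material
27 | (3R,5S,9R,10R)-11-[(2-oxo-2H-chromen-7-yl)oxy]drim-8(12)-en-3-yl 3-methylbutanoate | C=C1CC[C@@H]2C(C)(C)[C@H](OC(=O)CC(C)C)CC[C@@]2(C)[C@@H]1COc1ccc2ccc(=O)oc2c1 | target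

**Step count and risks**

Total step count: 16. Longest linear sequence: 15 steps (steps 1–3 and 5–16; step 4 makes the side-chain iodide 7).

Most likely to fail:

Step 9. What may go wrong: addition of t-BuLi to the lactone carbonyl, or protonation or coupling of the alkyllithium before it closes the ring. Fallback: ring B would be closed with a sulfone-stabilised carbanion instead. Starting from 13, displacement of iodide with PhSO2Na in DMF should give the phenyl sulfone F1. LiN(SiMe3)2 (2.2 equiv, THF, −78 to 0 °C) should deprotonate next to sulfur and bring about an intramolecular Claisen-type acylation on the lactone carbonyl, giving the β-keto sulfone F2 (mixture of C6 epimers). Reductive desulfonylation with Na(Hg)/Na2HPO4 in MeOH would rejoin the route at 16.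

Step 3. What may go wrong: slow transmetalation and protodeboronation of the hindered 1,1-disubstituted alkenylboronate, base-induced decomposition of the butenolide, or insufficient facial selectivity. Fallback: substrate control in place of catalyst control. Starting from 2, Mg in THF should give the Grignard reagent F3. Under CuBr·SMe2 catalysis (THF, −78 °C) it should add to commercially available (5R)-5-[(1R,2S,5R)-2-isopropyl-5-methylcyclohexyloxy]furan-2(5H)-one anti to the menthyloxy group, giving the trans adduct F4. NaBH4 in aqueous KOH followed by acidification to pH 3 (reduction of the unmasked formyl group and relactonisation, with loss of menthol) would rejoin the route at 5.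

Step 12. What may go wrong: over-reduction of the ketone, proton transfer to enolate 20 before alkylation, or O- and poly-methylation in liquid ammonia. Fallback: reduction and alkylation would be separated. Starting from 19, Li/NH3 (t-BuOH, 1 equiv) followed by a quench with Me3SiCl/Et3N should give the trimethylsilyl enol ether F5 with the trans ring fusion already in place. MeLi (THF, 0 °C) would regenerate the lithium enolate 20 free of ammonia and amide, and MeI/HMPA would then rejoin the route at 21.

**Further compounds**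

F1 | step 9 | (3S,4R)-3-[2-(2-ethyl-1,3-dioxolan-2-yl)ethyl]-3-methyl-4-[4-(phenylsulfonyl)but-1-en-2-yl]oxolan-2-one | CCC1(OCCO1)CC[C@@]2(C)[C@@H](C(=C)CCS(=O)(=O)c3ccccc3)COC2=O
F2 | step 9 | (2S,3R)-2-[2-(2-ethyl-1,3-dioxolan-2-yl)ethyl]-3-(hydroxymethyl)-2-methyl-4-methylidene-6-(phenylsulfonyl)cyclohexan-1-one (C6 epimers) | CCC1(OCCO1)CC[C@@]2(C)[C@H](CO)C(=C)CC(S(=O)(=O)c3ccccc3)C2=O
F3 | step 3 | {4-[(tert-butyldimethylsilyl)oxy]but-1-en-2-yl}magnesium bromide | C=C(CCO[Si](C)(C)C(C)(C)C)[Mg]Br
F4 | step 3 | (4S,5R)-4-{4-[(tert-butyldimethylsilyl)oxy]but-1-en-2-yl}-5-[(1R,2S,5R)-2-isopropyl-5-methylcyclohexyloxy]oxolan-2-one | O=C1C[C@@H](C(=C)CCO[Si](C)(C)C(C)(C)C)[C@H](O[C@@H]2C[C@H](C)CC[C@H]2C(C)C)O1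
F5 | step 12 | trimethylsilyl enol ether (C3–C4) of the trans-fused 4-methyl-3-ketone | C=C1CC[C@@H]2C(C)=C(O[Si](C)(C)C)CC[C@@]2(C)[C@@H]1CO[Si](C(C)C)(C(C)C)C(C)C
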